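**Plan**

1. Target: 3α,4β-dihydroxyeudesman-6β-yl benzoate (eudesmane numbering; ring A = C1–C5/C10, ring B = C5–C10; 5α-H, 7β-isopropyl, 10β-methyl, 4α-methyl). Ring B has oxygen on C6 beside the isopropyl-bearing C7 and a methyl on C10. This is the 2-isopropenylcyclohexanol unit that a 6-enal (formyl C6 on C5, isopropylidene C7=C11 on the C10 chain) forms by a carbonyl-ene reaction with itself.
2. Cuts, in order: the C3–O and C4–O bonds back to the C3=C4 alkene; the ester C–O; C6–C7 (ring B); C5–C6 (a [2,3]-shift from a C3 allylic ether); C4=C5 and C1–C10 (annulation of ring A).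
3. Forward: ring A is built from 2,6-dimethylhept-5-enal and ethyl vinyl ketone, the one-carbon unit C6 is moved onto C5, ring B is closed by the ene reaction, and C6, C3 and C4 are then adjusted.
4. Stereochemistry: C10 from the amine-catalysed Michael addition; a temporary C3 carbinol from a CBS reduction, relayed to C5 by the suprafacial [2,3]-shift; C7 (and C6) from the chair of the ene closure; final C6 by hydride attack anti to the 10β-methyl; C3/C4 by α-epoxidation and trans-diaxial opening.

Key step: step 6

Assumption: one enantiomer of the amine–thiourea of step 1 is taken to favour the (S)-adduct 3; a trial run shows which, and that one is used.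

**Step 1**
Reactants: 1 2,6-dimethylhept-5-enal (racemic); 2 ethyl vinyl ketone
Product: 4 (S)-2,4-dimethyl-4-(4-methylpent-3-en-1-yl)cyclohex-2-en-1-one, via keto aldehyde 3 (not isolated)
Conditions: 1-(trans-2-aminocyclohexyl)-3-[3,5-bis(trifluoromethyl)phenyl]thiourea (10 mol%, catalyst enantiomer chosen for the (S)-adduct 3), PhCO2H (10 mol%), toluene, 25 °C; then KOH, MeOH, 0 → 25 °C
Reagents that add atoms: none
Why: Enamine Michael addition of the α-branched aldehyde to the thiourea-bound vinyl ketone followed by base-induced aldol condensation (Robinson annulation) sets C10 by attack of one enamine face; since methyl and homoprenyl differ little the selectivity should be only moderate, which is tolerable because step 2 is reagent-controlled and material of the wrong C10 configuration then travels as a diastereomer that should be removable after step 6.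

**Step 2**
Reactants: 4 (S)-2,4-dimethyl-4-(4-methylpent-3-en-1-yl)cyclohex-2-en-1-one
Product: 5 (1S,4S)-2,4-dimethyl-4-(4-methylpent-3-en-1-yl)cyclohex-2-en-1-ol
Conditions: (R)-2-methyl-CBS-oxazaborolidine [(R)-1-methyl-3,3-diphenyltetrahydro-1H,3H-pyrrolo[1,2-c][1,3,2]oxazaborole] (15 mol%), catecholborane, toluene, −78 °C; aq. NaOH work-up
Reagents that add atoms: none
Why: Corey–Bakshi–Shibata reduction in which the α-methylalkenyl arm acts as the large group, so hydride should enter from the α face and give the 3β (1S) carbinol cis to the C10 methyl, while catecholborane leaves the trisubstituted alkenes alone.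

**Step 3**
Reactants: 5 (1S,4S)-2,4-dimethyl-4-(4-methylpent-3-en-1-yl)cyclohex-2-en-1-ol; 6 tributyl(iodomethyl)stannane
Product: 7 tributyl({[(1S,4S)-2,4-dimethyl-4-(4-methylpent-3-en-1-yl)cyclohex-2-en-1-yl]oxy}methyl)stannane
Conditions: KH, THF, 0 °C; then 6, 25 °C
Reagents that add atoms: none
Why: Williamson etherification of the potassium alkoxide with the primary iodide takes place at oxygen and leaves both stereocentres untouched.

**Step 4**
Reactants: 7 tributyl({[(1S,4S)-2,4-dimethyl-4-(4-methylpent-3-en-1-yl)cyclohex-2-en-1-yl]oxy}methyl)stannane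
Product: 9 [(1R,6S)-2,6-dimethyl-6-(4-methylpent-3-en-1-yl)cyclohex-2-en-1-yl]methanol, via lithiomethyl ether 8 (not isolated)
Conditions: n-BuLi, THF, −78 → −20 °C; then H2O
Reagents that add atoms: none
Why: Wittig–Still rearrangement, in which tin–lithium exchange gives the α-alkoxymethyllithium and a suprafacial [2,3]-sigmatropic shift through a five-membered envelope delivers the CH2O unit to C5 on the β face that carried the C3 oxygen (cis to the C10 methyl) while the double bond moves to C3=C4.

**Step 5**
Reactants: 9 [(1R,6S)-2,6-dimethyl-6-(4-methylpent-3-en-1-yl)cyclohex-2-en-1-yl]methanol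
Product: 10 (1R,6S)-2,6-dimethyl-6-(4-methylpent-3-en-1-yl)cyclohex-2-ene-1-carbaldehyde
Conditions: Dess–Martin periodinane, NaHCO3, CH2Cl2, 0 °C; crude product used at once
Reagents that add atoms: none
Why: Dess–Martin oxidation under bicarbonate buffering is fast and neutral, so the β,γ-unsaturated aldehyde should form without migration of the double bond or epimerisation at C5.

**Step 6**
Reactants: 10 (1R,6S)-2,6-dimethyl-6-(4-methylpent-3-en-1-yl)cyclohex-2-ene-1-carbaldehyde
Product: 11 eudesma-3,11-dien-6α-ol (5α-H, 7β-isopropenyl, 10β-methyl)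
Conditions: Me2AlCl (1.5 equiv), CH2Cl2, −78 °C; then cold 1 M HCl
Reagents that add atoms: none
Why: Me2AlCl binds the formyl oxygen, C6 is attacked by C7 of the trisubstituted alkene while a hydrogen of an allylic methyl group passes to oxygen in a concerted six-electron carbonyl-ene reaction, and the aluminium alkoxide then loses methane so that no free acid remains. The closest known reaction is the Lewis-acid cyclisation of citronellal to isopulegol, whose carbon chain is present here with its C2–C3 bond embedded in ring A. Ring B closes in the 6-exo mode through a chair in which the formyl group and the C9 chain are trans-diequatorial on ring A, which leads to the trans-decalin. C7 is fixed by the equatorial position of the reacting alkene in this chair (7β-isopropenyl), and C6 by the equatorial aluminium-bound oxygen (6α-OH), an axial oxygen being disfavoured by the 1,3-diaxial C10 methyl. The step needs the ene pathway to win over conjugation or epimerisation of the β,γ-unsaturated aldehyde and over a stepwise cation–olefin course; the low temperature, the proton-scavenging aluminium reagent and the polarisation of the alkene towards the tertiary C11 should secure this. Either C6 epimer converges on the same ketone in step 8, so only C7 has to be right here.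

**Step 7**
Reactants: 11 eudesma-3,11-dien-6α-ol
Product: 12 eudesm-3-en-6α-ol (5α-H, 7β-isopropyl, 10β-methyl)
Conditions: H2 (1 atm), RhCl(PPh3)3 (5 mol%), benzene–EtOH, 25 °C
Reagents that add atoms: none
Why: Homogeneous hydrogenation with RhCl(PPh3)3 reduces the unhindered 1,1-disubstituted isopropenyl group much faster than the trisubstituted ring alkene and creates no new stereocentre.

**Step 8**
Reactants: 12 eudesm-3-en-6α-ol
Product: 13 eudesm-3-en-6-one (5α-H, 7β-isopropyl, 10β-methyl)
Conditions: Dess–Martin periodinane, NaHCO3, CH2Cl2, 0 °C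
Reagents that add atoms: none
Why: Dess–Martin oxidation of the hindered secondary alcohol under buffered, non-enolising conditions should give the β,γ-unsaturated ketone with C5 and C7 intact.

**Step 9**
Reactants: 13 eudesm-3-en-6-one
Product: 14 eudesm-3-en-6β-ol (5α-H, 7β-isopropyl, 10β-methyl)
Conditions: NaBH4, CeCl3·7H2O, MeOH, −40 °C
Reagents that add atoms: none
Why: Borohydride reduction in which the axial 10β-methyl blocks the β face, so hydride should attack from the α face and give the axial 6β-alcohol as with 6-oxo-5α-steroids, the cerium salt keeping the medium non-basic so that the double bond stays at C3=C4.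

**Step 10**
Reactants: 14 eudesm-3-en-6β-ol
Product: 15 eudesm-3-en-6β-yl benzoate
Conditions: n-BuLi (1.05 equiv), THF, −78 °C; then BzCl, −78 → 0 °C
Reagents that add atoms: benzoyl chloride, O=C(Cl)c1ccccc1
Why: O-Acylation of the preformed lithium alkoxide overcomes the hindrance of the axial hydroxyl flanked by the isopropyl group and the syn-axial C10 methyl, with retention at C6.

**Step 11**
Reactants: 15 eudesm-3-en-6β-yl benzoate
Product: 16 3α,4α-epoxyeudesman-6β-yl benzoate
Conditions: mCPBA, CH2Cl2, 0 °C
Reagents that add atoms: 3-chloroperoxybenzoic acid (mCPBA), OOC(=O)c1cccc(Cl)c1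
Why: Prilezhaev epoxidation from the α face, because the β face of C3=C4 is screened by the axial C10 methyl and the axial 6β-benzoate.

**Step 12**
Reactants: 16 3α,4α-epoxyeudesman-6β-yl benzoate
Product: 17 3α,4β-dihydroxyeudesman-6β-yl benzoate, (3R,4R,5S,6R,7S,10S), the target
Conditions: HClO4 (cat.), THF–H2O, 0 → 25 °C
Reagents that add atoms: water, O
Why: Acid-catalysed epoxide hydrolysis in which the protonated epoxide opens at the tertiary C4 with inversion and trans-diaxially (Fürst–Plattner), oxygen entering on the β face either directly as water or with anchimeric help from the syn-axial benzoate carbonyl, so that C3 keeps its α-oxygen and the 3α,4β-diol results.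

**Compound list**

1 | 2,6-dimethylhept-5-enal (racemic) | CC(CCC=C(C)C)C=O | starting material
2 | ethyl vinyl ketone (pent-1-en-3-one) | CCC(=O)C=C | starting material
3 | (S)-2-methyl-2-(4-methylpent-3-en-1-yl)-5-oxoheptanal (formed in situ) | O=C[C@@](C)(CCC=C(C)C)CCC(=O)CC | intermediate
4 | (S)-2,4-dimethyl-4-(4-methylpent-3-en-1-yl)cyclohex-2-en-1-one | O=C1CC[C@](C)(CCC=C(C)C)C=C1C | intermediate
5 | (1S,4S)-2,4-dimethyl-4-(4-methylpent-3-en-1-yl)cyclohex-2-en-1-ol | O[C@H]1CC[C@](C)(CCC=C(C)C)C=C1C | intermediate
6 | tributyl(iodomethyl)stannane | CCCC[Sn](CCCC)(CCCC)CI | starting material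
7 | tributyl({[(1S,4S)-2,4-dimethyl-4-(4-methylpent-3-en-1-yl)cyclohex-2-en-1-yl]oxy}methyl)stannane | CCCC[Sn](CCCC)(CCCC)CO[C@H]1CC[C@](C)(CCC=C(C)C)C=C1C | intermediate
8 | ({[(1S,4S)-2,4-dimethyl-4-(4-methylpent-3-en-1-yl)cyclohex-2-en-1-yl]oxy}methyl)lithium (formed in situ) | [Li]CO[C@H]1CC[C@](C)(CCC=C(C)C)C=C1C | intermediate
9 | [(1R,6S)-2,6-dimethyl-6-(4-methylpent-3-en-1-yl)cyclohex-2-en-1-yl]methanol | OC[C@H]1C(C)=CCC[C@]1(C)CCC=C(C)C | intermediate
10 | (1R,6S)-2,6-dimethyl-6-(4-methylpent-3-en-1-yl)cyclohex-2-ene-1-carbaldehyde (formyl cis to the C6 methyl) | O=C[C@H]1C(C)=CCC[C@]1(C)CCC=C(C)C | intermediate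
11 | eudesma-3,11-dien-6α-ol (5α-H, 7β-isopropenyl, 10β-methyl) | CC(=C)[C@@H]1CC[C@@]2(C)CCC=C(C)[C@@H]2[C@H]1O | intermediate
12 | eudesm-3-en-6α-ol (5α-H, 7β-isopropyl, 10β-methyl) | CC(C)[C@@H]1CC[C@@]2(C)CCC=C(C)[C@@H]2[C@H]1O | intermediate
13 | eudesm-3-en-6-one (5α-H, 7β-isopropyl, 10β-methyl) | CC(C)[C@@H]1CC[C@@]2(C)CCC=C(C)[C@@H]2C1=O | intermediate
14 | eudesm-3-en-6β-ol (5α-H, 7β-isopropyl, 10β-methyl) | CC(C)[C@@H]1CC[C@@]2(C)CCC=C(C)[C@@H]2[C@@H]1O | intermediate
15 | eudesm-3-en-6β-yl benzoate | CC(C)[C@@H]1CC[C@@]2(C)CCC=C(C)[C@@H]2[C@@H]1OC(=O)c1ccccc1 | intermediate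
16 | 3α,4α-epoxyeudesman-6β-yl benzoate | CC(C)[C@@H]1CC[C@@]2(C)CC[C@H]3O[C@@]3(C)[C@@H]2[C@@H]1OC(=O)c1ccccc1 | intermediate
17 | 3α,4β-dihydroxyeudesman-6β-yl benzoate (5α-H, 7β-isopropyl, 10β-methyl, 4α-methyl) | CC(C)[C@@H]1CC[C@@]2(C)CC[C@@H](O)[C@](C)(O)[C@@H]2[C@@H]1OC(=O)c1ccccc1 | target

**Count**

Total step count: 12. Longest linear sequence: 12 steps (1 → 17).

**Steps most likely to fail, with fallbacks**

Step 1. The process at risk is the discrimination between methyl and homoprenyl in the enamine, which may be too weak, so that too little of the (S)-series forms and much material is lost as diastereomers after step 2. The fallback replaces catalyst control by auxiliary control. It does not set out from a route intermediate but, in place of 1 and 2, from commercial (S)-valinol and 5-oxoheptanoic acid. Condensation in refluxing toluene with removal of water should give the bicyclic lactam (3S,8aR)-8a-ethyl-3-isopropylhexahydro-5H-[1,3]oxazolo[3,2-a]pyridin-5-one F1. LDA and MeI would give the 6-methyl lactam F2 as an epimer mixture. A second enolisation and alkylation with 5-iodo-2-methylpent-2-ene (from the commercial bromide and NaI) should place the homoprenyl group on the endo face, anti to the angular ethyl group, and give the (3S,6S,8aR)-6-methyl-6-(4-methylpent-3-en-1-yl) lactam F3. Reduction with Red-Al to the carbinolamine F4 and hydrolysis with aqueous Bu4N H2PO4 in ethanol would release (S)-valinol and the keto aldehyde 3, which is closed with KOH as in step 1. The route is rejoined at 3 and then 4.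

Step 4. The process at risk is the bond formation at C5 next to the quaternary C10, which may lose to a [1,2]-shift or to simple protonation of the lithiomethyl ether. The fallback sets out from 5 and comes back at 9, replacing the anionic rearrangement by a carbamate-directed syn-SN2′ substitution. Alcohol 5 and PhNCO (DMAP, CH2Cl2) would give the N-phenylcarbamate F5. Deprotonation with MeLi, then CuI and [(isopropoxy)dimethylsilyl]methylmagnesium chloride (THF, −78 → 0 °C), should deliver the silylmethyl group to C5 on the face of the carbamate and give the silane {[(1R,6S)-2,6-dimethyl-6-(4-methylpent-3-en-1-yl)cyclohex-2-en-1-yl]methyl}(isopropoxy)dimethylsilane F6. Tamao oxidation (H2O2, KF, KHCO3, THF–MeOH) would then give 9.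

Step 8 (with step 9). The process at risk is migration of the C3=C4 double bond into conjugation with the C6 carbonyl during oxidation or reduction, which would destroy the C5 stereocentre. The fallback sets out from 12 and comes back at 16; it removes the alkene before the ketone is made. mCPBA should epoxidise 12 from the α face to 3α,4α-epoxyeudesman-6α-ol F7. Dess–Martin oxidation would give 3α,4α-epoxyeudesman-6-one F8. NaBH4/CeCl3 at low temperature should give 3α,4α-epoxyeudesman-6β-ol F9 by the same α-face attack. Benzoylation as in step 10 would give 16, which continues with step 12.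

**Further compounds**

F1 | step 1 | (3S,8aR)-8a-ethyl-3-isopropylhexahydro-5H-[1,3]oxazolo[3,2-a]pyridin-5-one | CC[C@@]12CCCC(=O)N1[C@@H](C(C)C)CO2
F2 | step 1 | (3S,8aR)-8a-ethyl-3-isopropyl-6-methylhexahydro-5H-[1,3]oxazolo[3,2-a]pyridin-5-one (C6 epimers) | CC[C@@]12CCC(C)C(=O)N1[C@@H](C(C)C)CO2
F3 | step 1 | (3S,6S,8aR)-8a-ethyl-3-isopropyl-6-methyl-6-(4-methylpent-3-en-1-yl)hexahydro-5H-[1,3]oxazolo[3,2-a]pyridin-5-one | CC[C@@]12CC[C@](C)(CCC=C(C)C)C(=O)N1[C@@H](C(C)C)CO2
F4 | step 1 | (3S,6S,8aR)-8a-ethyl-3-isopropyl-6-methyl-6-(4-methylpent-3-en-1-yl)hexahydro-5H-[1,3]oxazolo[3,2-a]pyridin-5-ol (carbinolamine, C5 epimers) | CC[C@@]12CC[C@](C)(CCC=C(C)C)C(O)N1[C@@H](C(C)C)CO2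
F5 | step 4 | (1S,4S)-2,4-dimethyl-4-(4-methylpent-3-en-1-yl)cyclohex-2-en-1-yl N-phenylcarbamate | O=C(Nc1ccccc1)O[C@H]1CC[C@](C)(CCC=C(C)C)C=C1C
F6 | step 4 | {[(1R,6S)-2,6-dimethyl-6-(4-methylpent-3-en-1-yl)cyclohex-2-en-1-yl]methyl}(isopropoxy)dimethylsilane | CC(C)O[Si](C)(C)C[C@H]1C(C)=CCC[C@]1(C)CCC=C(C)C
F7 | step 8 | 3α,4α-epoxyeudesman-6α-ol | CC(C)[C@@H]1CC[C@@]2(C)CC[C@H]3O[C@@]3(C)[C@@H]2[C@H]1O
F8 | step 8 | 3α,4α-epoxyeudesman-6-one | CC(C)[C@@H]1CC[C@@]2(C)CC[C@H]3O[C@@]3(C)[C@@H]2C1=O
F9 | step 8 | 3α,4α-epoxyeudesman-6β-ol | CC(C)[C@@H]1CC[C@@]2(C)CC[C@H]3O[C@@]3(C)[C@@H]2[C@@H]1O
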